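Everything rests on cutting the cyclobutane (Ca on the C9 methylene, Cb the CMe2 carbon, Cc bearing isopropenyl, Cd the ring CH2) at Cc–Cd and Cb–Ca. Because Cb lies between the ring stereocentres, this leaves C9–Ca–Cd as a plain allyl group on C8 of the still-aromatic chromanone ring and Cb–Cc as an isobutyryl unit. One [2+2] cycloaddition of a C2-symmetric isobutyramide keteniminium salt with that allyl group forms both bonds, the four-membered ring and the Ca stereocentre, leaving a ketone at Cc for the isopropenyl group. The precursor is the hexasubstituted 8-allyl-7-silyloxy chromanone whose C5 oxygen and acid chain are held as a dihydrocoumarin lactone.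

Key step: step 10

Remarks on the chemistry
- Locants: 3, 5 and 7 carry coumarin numbering. From 8 on the chromanone ring is O1, C2, C3, C4, C4a, C5–C8, C8a; the lactone runs from the C5 oxygen through C=O and CH2 to the propyl-bearing carbon C1′ on C6; C9 is the methylene on C8.
- Assumption: (2R,5R)-2,5-dimethylpyrrolidine, tigloyl chloride, isopropenylmagnesium bromide solution and prenyl acetate are taken as commercial.
- Assumption: the sense of induction of the bisphosphine (step 5), the auxiliary (step 10) and the Trost ligand (step 13) cannot be assigned beforehand; one enantiomer is written, its antipode is equally available, and the two outcomes are diastereomers in each case.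
- The CIP label of Ca is R in 19 and 22 and S in 23 to 28 through a change of priorities only; the atom is untouched.
- The two phenolic oxygens flanking C6 are meta to each other and cannot both bond to the lactone carbonyl, so the lactone cannot migrate by direct acyl transfer. Its position is fixed on the rigid coumarin in step 2 and holds as long as ring-opening nucleophiles are kept away while the C7 hydroxyl is free.

Step 1
Reactants: 1 phloroglucinol; 2 ethyl 3-oxohexanoate
Product: 3 5,7-dihydroxy-4-propylcoumarin
Conditions: conc. H2SO4, 0 °C to rt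
Reagents that add atoms: none
Why: Pechmann condensation, in which the β-keto ester alkylates and lactonises the symmetric triol so that a single coumarin can form.

Step 2
Reactants: 3; 4 tigloyl chloride
Product: 5 5,7-dihydroxy-8-tigloyl-4-propylcoumarin
Conditions: AlCl3 (4 equiv), PhNO2/ClCH2CH2Cl, rt to 60 °C; then 1 M HCl, 0 °C
Reagents that add atoms: none
Why: Friedel–Crafts acylation, which on 5,7-dihydroxy-4-alkylcoumarins goes mainly to C8; doing it before the lactone is saturated places the lactone oxygen next to the acyl-bearing carbon, which a dihydrocoumarin (two interchangeable ring positions) would not guarantee.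

Step 3
Reactants: 5; 6 allyl alcohol
Product: 7 5-allyloxy-7-hydroxy-8-tigloyl-4-propylcoumarin
Conditions: PPh3, DIAD, THF, 0 °C to rt
Reagents that add atoms: none
Why: Mitsunobu etherification, selective for the 5-hydroxyl because the 7-hydroxyl is held in a hydrogen bond to the enone carbonyl, and neutral, so that the racemic base-induced closure of that hydroxyl onto the enone is avoided.

Step 4
Reactants: 7
Product: 8 (2R,3S)-7-allyloxy-2,3-dimethylchromanone fused to the unsaturated 4-propylcoumarin lactone
Conditions: quinine (20 mol %), PhCl, 15 °C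
Reagents that add atoms: none
Why: Alkaloid-catalysed intramolecular oxa-Michael addition, in which the ion-paired phenol adds to one face of the tigloyl β-carbon and the enol is protonated; on 7-hydroxy-8-tigloylcoumarins this is known to give the cis-2,3-dimethylchromanone as kinetic product, the (2R,3S) enantiomer being expected from quinine and its mirror image from quinidine.

Step 5
Reactants: 8
Product: 10 (1′S)-7-allyloxy dihydrocoumarin chroman-4-ol (both C4 epimers), via bis-silylated reduction product 9 (not isolated)
Conditions: Cu(OAc)2·H2O (5 mol %), (R)-DTBM-SEGPHOS (5.5 mol %), (EtO)2MeSiH (5 equiv), toluene, 0 °C to rt; then NH4F, MeOH, rt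
Reagents that add atoms: none
Why: Copper hydride asymmetric conjugate reduction of a coumarin, in which the bisphosphine-bound CuH delivers hydride to one face of the propyl-bearing carbon to set C1′ as S; the chromanone carbonyl is hydrosilylated as well (corrected in step 6), the absence of a proton source keeps the lactone as its silyl ketene acetal and so prevents reduction to the lactol, and the isolated allyl alkene is not attacked at this temperature.

Step 6
Reactants: 10
Product: 11 (2R,3S,1′S)-7-allyloxy lactone-chromanone tricycle
Conditions: Dess–Martin periodinane, pyridine, CH2Cl2, 0 °C to rt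
Reagents that add atoms: none
Why: Dess–Martin oxidation of the benzylic alcohol restores the chromanone without base or strong acid, so the cis C2/C3 relationship is kept (the same reagent would also return any lactol to the lactone).

Step 7
Reactants: 11
Product: 12 (2R,3S,1′S)-8-allyl-7-hydroxy lactone-chromanone tricycle
Conditions: 1,2-dichlorobenzene (degassed), 180 °C, sealed tube
Reagents that add atoms: none
Why: Aromatic Claisen rearrangement, a [3,3] shift to C8 as the only free ortho position followed by tautomerisation, run without acid, base or nucleophile so that neither the cis chromanone nor the lactone position is disturbed.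

Step 8
Reactants: 12
Product: 13 (2R,3S,1′S)-8-allyl-7-(tert-butyldimethylsilyloxy) lactone-chromanone tricycle
Conditions: TBSOTf (1.1 equiv), 2,6-lutidine, CH2Cl2, −40 to 0 °C
Reagents that add atoms: tert-butyldimethylsilyl triflate, CC(C)(C)[Si](C)(C)OS(=O)(=O)C(F)(F)F
Why: O-Silylation of the doubly ortho-substituted phenol with a silyl triflate and a hindered base, which is fast at low temperature and avoids nucleophilic amines that could open the aryl lactone; the silyl ether later serves as a latent phenoxide.

Step 9
Reactants: 14 isobutyryl chloride; 15 (2R,5R)-2,5-dimethylpyrrolidine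
Product: 16 1-[(2R,5R)-2,5-dimethylpyrrolidin-1-yl]-2-methylpropan-1-one
Conditions: Et3N, CH2Cl2, 0 °C to rt
Reagents that add atoms: none
Why: Schotten–Baumann-type N-acylation of the secondary amine.

Step 10
Reactants: 13; 16
Product: 19 8-{[(1R)-2,2-dimethyl-3-oxocyclobutyl]methyl}-7-silyloxy tricycle, via keteniminium triflate 17 (not isolated), via cyclobutaniminium triflate 18 (not isolated)
Conditions: 16 (3 equiv), (CF3SO2)2O, 2,4,6-collidine, ClCH2CH2Cl, −20 °C to rt; then 13, 70 °C; then H2O, THF, 40 °C
Reagents that add atoms: water, O
Why: Triflic anhydride activates the amide oxygen of 16 and collidine removes the α-hydrogen to give keteniminium triflate 17; the terminal alkene carbon Cd attacks its central electrophilic carbon (the future Cc) while positive charge builds at the internal carbon Ca, and the enamine-like CMe2 carbon Cb closes onto Ca before any bond rotation, so the four-membered ring forms in an intermolecular, asynchronous, suprafacial [2+2] cycloaddition whose second bond is the collapse of the incipient 1,4-dipole, and water then cleaves iminium salt 18 to the ketone. The closest known reaction is the cycloaddition of isobutyramide-derived keteniminium triflates, including those of C2-symmetric pyrrolidines, with unactivated 1-alkenes to give 3-substituted 2,2-dimethylcyclobutanones. The regiochemistry (Cc to Cd, Cb to Ca) follows from the polarity of the partners, since the charge is better carried by the secondary carbon. The one new stereocentre, Ca, is controlled by the auxiliary: from either side one pyrrolidine methyl blocks a quadrant of the keteniminium ion, so the C9 arm of the alkene turns away from it and one alkene face bonds. The step needs reaction at the allyl group only, which the substrate secures because the arene is fully substituted, the phenol is silylated and the keteniminium ion is formed before 13 is added; the remote core gives no face control, so a Ca epimer would be a diastereomer and is removed by chromatography.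

Step 11
Reactants: 19; 20 isopropenylmagnesium bromide
Product: 22 methyl carbonate of the Cc tertiary allylic alcohol (Cc R; oxygen cis and isopropenyl trans to C9), via dichlorocerium alkoxide 21 (not isolated)
Conditions: 20 (1.3 equiv), CeCl3 (anhydrous), THF, −78 °C; then 19, −78 °C; then ClCO2Me (3 equiv), −78 to 0 °C
Reagents that add atoms: methyl chloroformate, COC(=O)Cl
Why: Organocerium 1,2-addition and O-acylation of the alkoxide in the same flask; the weakly basic reagent adds to the strained cyclobutanone far faster than to the aryl lactone or the deactivated chromanone carbonyl and enters anti to the C9 arm (the gem-dimethyl group shields both faces alike), which sets Cc provisionally with the oxygen cis to C9.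

Step 12
Reactants: 22
Product: 23 8-{[(1S,3R)-3-isopropenyl-2,2-dimethylcyclobutyl]methyl}-7-silyloxy tricycle
Conditions: Pd(OAc)2 (10 mol %), n-Bu3P (10 mol %), HCO2NH4 (3 equiv), THF, 40 °C
Reagents that add atoms: none
Why: Palladium-catalysed formate hydrogenolysis of a tertiary allylic carbonate: zerovalent palladium ionises the carbonate with inversion and so sits on the face anti to C9, and the formate hydride passes from the metal to the ring terminus Cc on that face, giving the 1,1-disubstituted alkene with isopropenyl cis to C9 (Cc R); equilibration of the allyl complex through its CH2 terminus would favour the same, less hindered face, and β-hydride elimination is disfavoured because it would give a cyclobutene.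

Step 13
Reactants: 23; 24 prenyl acetate
Product: 26 (8R)-8-prenyl dienone lactone (C7 ketone; C5=C6 and C4a=C8a double bonds), via tetrabutylammonium phenoxide 25 (not isolated)
Conditions: Bu4N[Ph3SiF2] (1.1 equiv), THF, 0 °C; then Pd2(dba)3·CHCl3 (2.5 mol %), (R,R)-DACH-phenyl Trost ligand (7.5 mol %), 24 (1.5 equiv), CH2Cl2/THF, 0 °C to rt
Reagents that add atoms: none
Why: Fluoride frees the phenoxide as its ammonium salt, and a dearomatising Tsuji–Trost allylation under zerovalent palladium then bonds the CH2 end of the prenyl unit to C8, the ortho carbon with the less branched substituent, while the chiral ligand selects the face of the flat phenoxide so that C8 becomes R; any O-prenyl ether can re-ionise under the catalyst, and the dienone is stabilised as a doubly vinylogous ester.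

Step 14
Reactants: 26
Product: 28 target acid CNP0364345.1, via dilithium carboxylate enolate 27 (not isolated)
Conditions: LiOH (3 equiv), THF/H2O, 0 °C; then 1 M HCl to pH 3, 0 °C
Reagents that add atoms: lithium hydroxide, [Li+].[OH-]
Why: Saponification of the enol lactone (a vinylogous anhydride, far more labile than an ordinary ester) gives the carboxylate and the enolised triketone, whose anionic form shields C3 from epimerisation until acidification releases the target.

Compound list
1 | phloroglucinol | Oc1cc(O)cc(O)c1 | starting material
2 | ethyl 3-oxohexanoate | CCCC(=O)CC(=O)OCC | starting material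
3 | 5,7-dihydroxy-4-propyl-2H-chromen-2-one | CCCC1=CC(=O)Oc2cc(O)cc(O)c12 | intermediate
4 | tigloyl chloride, (E)-2-methylbut-2-enoyl chloride | C/C=C(\C)C(=O)Cl | starting material
5 | 5,7-dihydroxy-8-[(E)-2-methylbut-2-enoyl]-4-propyl-2H-chromen-2-one | CCCC1=CC(=O)Oc2c(C(=O)/C(C)=C/C)c(O)cc(O)c12 | intermediate
6 | allyl alcohol | C=CCO | starting material
7 | 5-(allyloxy)-7-hydroxy-8-[(E)-2-methylbut-2-enoyl]-4-propyl-2H-chromen-2-one | CCCC1=CC(=O)Oc2c(C(=O)/C(C)=C/C)c(O)cc(OCC=C)c12 | intermediate
8 | (2R,3S)-7-allyloxy-2,3-dimethylchroman-4-one with the unsaturated lactone O5–CO–CH=C(propyl)–C6 (cis-chromanone coumarin) | C=CCOc1cc2O[C@H](C)[C@H](C)C(=O)c2c3OC(=O)C=C(CCC)c13 | intermediate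
9 | C4 diethoxymethylsilyl ether and lactone diethoxymethylsilyl ketene acetal of 10 | C=CCOc1cc2O[C@H](C)[C@H](C)C(O[Si](C)(OCC)OCC)c2c3OC(O[Si](C)(OCC)OCC)=C[C@H](CCC)c13 | intermediate (not isolated)
10 | (1′S)-7-allyloxy-cis-2,3-dimethylchroman-4-ol with saturated lactone, both C4 epimers | C=CCOc1cc2O[C@H](C)[C@H](C)C(O)c2c3OC(=O)C[C@H](CCC)c13 | intermediate
11 | (2R,3S,1′S)-7-allyloxy lactone-chromanone tricycle | C=CCOc1cc2O[C@H](C)[C@H](C)C(=O)c2c3OC(=O)C[C@H](CCC)c13 | intermediate
12 | (2R,3S,1′S)-8-allyl-7-hydroxy lactone-chromanone tricycle | C=CCc1c(O)c2[C@@H](CCC)CC(=O)Oc2c3c1O[C@H](C)[C@H](C)C3=O | intermediate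
13 | (2R,3S,1′S)-8-allyl-7-(tert-butyldimethylsilyloxy) lactone-chromanone tricycle (key-step precursor) | C=CCc1c(O[Si](C)(C)C(C)(C)C)c2[C@@H](CCC)CC(=O)Oc2c3c1O[C@H](C)[C@H](C)C3=O | intermediate
14 | isobutyryl chloride | CC(C)C(=O)Cl | starting material
15 | (2R,5R)-2,5-dimethylpyrrolidine | N1[C@H](C)CC[C@H]1C | starting material
16 | 1-[(2R,5R)-2,5-dimethylpyrrolidin-1-yl]-2-methylpropan-1-one | CC(C)C(=O)N1[C@H](C)CC[C@H]1C | intermediate
17 | (2R,5R)-2,5-dimethyl-1-(2-methylprop-1-en-1-ylidene)pyrrolidinium triflate (keteniminium salt) | CC(C)=C=[N+]1[C@H](C)CC[C@H]1C.[O-]S(=O)(=O)C(F)(F)F | intermediate (not isolated)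
18 | cyclobutaniminium triflate of 19 with the (2R,5R)-pyrrolidine on Cc | [N+]5(=C1C[C@@H](Cc2c(O[Si](C)(C)C(C)(C)C)c3[C@@H](CCC)CC(=O)Oc3c4c2O[C@H](C)[C@H](C)C4=O)C1(C)C)[C@H](C)CC[C@H]5C.[O-]S(=O)(=O)C(F)(F)F | intermediate (not isolated)
19 | 8-{[(1R)-2,2-dimethyl-3-oxocyclobutyl]methyl}-7-silyloxy tricycle (key-step product) | O=C1C[C@@H](Cc2c(O[Si](C)(C)C(C)(C)C)c3[C@@H](CCC)CC(=O)Oc3c4c2O[C@H](C)[C@H](C)C4=O)C1(C)C | intermediate
20 | isopropenylmagnesium bromide | C=C(C)[Mg]Br | starting material
21 | dichlorocerium alkoxide of the Cc tertiary alcohol (oxygen cis to C9) | C=C(C)[C@]1(O[Ce](Cl)Cl)C[C@@H](Cc2c(O[Si](C)(C)C(C)(C)C)c3[C@@H](CCC)CC(=O)Oc3c4c2O[C@H](C)[C@H](C)C4=O)C1(C)C | intermediate (not isolated)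
22 | methyl carbonate of the Cc tertiary allylic alcohol (Ca R, Cc R; oxygen cis, isopropenyl trans to C9) | C=C(C)[C@]1(OC(=O)OC)C[C@@H](Cc2c(O[Si](C)(C)C(C)(C)C)c3[C@@H](CCC)CC(=O)Oc3c4c2O[C@H](C)[C@H](C)C4=O)C1(C)C | intermediate
23 | 8-{[(1S,3R)-2,2-dimethyl-3-(prop-1-en-2-yl)cyclobutyl]methyl}-7-silyloxy tricycle | C=C(C)[C@H]1C[C@@H](Cc2c(O[Si](C)(C)C(C)(C)C)c3[C@@H](CCC)CC(=O)Oc3c4c2O[C@H](C)[C@H](C)C4=O)C1(C)C | intermediate
24 | prenyl acetate (3-methylbut-2-en-1-yl acetate) | CC(C)=CCOC(C)=O | starting material
25 | tetrabutylammonium C7 phenoxide of desilylated 23 | C=C(C)[C@H]1C[C@@H](Cc2c([O-])c3[C@@H](CCC)CC(=O)Oc3c4c2O[C@H](C)[C@H](C)C4=O)C1(C)C.CCCC[N+](CCCC)(CCCC)CCCC | intermediate (not isolated)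
26 | (8R)-8-prenyl-8-(cyclobutylmethyl) cyclohexadienone with the enol lactone intact | C=C(C)[C@H]1C[C@@H](C[C@@]2(CC=C(C)C)C(=O)C5=C(OC(=O)C[C@@H]5CCC)C4=C2O[C@H](C)[C@H](C)C4=O)C1(C)C | intermediate
27 | dilithium carboxylate enolate of 28 | C=C(C)[C@H]1C[C@@H](C[C@@]2(CC=C(C)C)C(=O)C([C@@H](CCC)CC(=O)[O-])=C([O-])C3=C2O[C@H](C)[C@H](C)C3=O)C1(C)C.[Li+].[Li+] | intermediate (not isolated)
28 | CNP0364345.1 (C2 R, C3 S, C1′ S, C8 R, Ca S, Cc R) | C=C(C)[C@H]1C[C@@H](C[C@@]2(CC=C(C)C)C(=O)C([C@@H](CCC)CC(=O)O)=C(O)C3=C2O[C@H](C)[C@H](C)C3=O)C1(C)C | target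

Total step count: 14. Longest linear sequence: 13 (steps 1 to 8 and 10 to 14; step 9 is the side branch).

Steps most likely to fail

1. Step 13 (prenylation at C8). What may go wrong: alkylation of the phenoxide on oxygen in place of C8, or too little discrimination between the two faces of the flat phenoxide by the ligand. Fallback: setting out from 23, LiOH in aqueous THF removes the silyl group and opens the lactone, giving the acylphloroglucinol acid F1 as its trilithium salt in solution. Prenyl bromide is added to this alkaline solution at 0 °C; this is the classical C-alkylation of acylphloroglucinol anions, whose charge is spread over the triketone system and which alkylate on ring carbon, here at the less hindered C8. Acidification gives the target 28 together with its C8 epimer F2, which is removed by preparative HPLC. The fallback rejoins the route at 28.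

2. Step 10 (cycloaddition). What may go wrong: weak or mismatched face selection by the auxiliary, capture of the positive charge developing at Ca by a flanking aryl oxygen, or epimerisation at C3 under collidinium triflate at 70 °C. Fallback: setting out from 13, the achiral tetramethylketeniminium ion is made without base or triflic anhydride from 1-chloro-N,N,2-trimethylprop-1-en-1-amine and ZnCl2 in CH2Cl2 at rt, the α-chloroenamine route to keteniminium salts, which adds to 1-alkenes at lower temperature. The resulting dimethyliminium salt F3 is hydrolysed with water to 19 and its Ca epimer F4, and the two diastereomers are separated by chromatography. The fallback rejoins the route at 19.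

3. Step 5 (conjugate reduction). What may go wrong: slow hydride transfer to the hindered, electron-rich coumarin, or poor face control by the bulky chiral ligand. Fallback: setting out from 8, catalyst control is given up. CuH on the achiral and much more reactive ligand 1,2-bis(diphenylphosphino)benzene (Cu(OAc)2·H2O, polymethylhydrosiloxane, toluene, rt, then NH4F/MeOH) reduces the coumarin to both C1′ epimers, 10 and the (1′R) chromanol F5. Oxidation as in step 6 gives 11 and its C1′ epimer F6, which are diastereomers through the C2 and C3 centres and are separated by chromatography. The fallback rejoins the route at 11.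

Further compounds
F1 | step 13 | (3S)-3-{5,7-dihydroxy-8-[((1S,3R)-3-isopropenyl-2,2-dimethylcyclobutyl)methyl]-(2R,3S)-2,3-dimethyl-4-oxochroman-6-yl}hexanoic acid | C=C(C)[C@H]1C[C@@H](Cc2c(O)c([C@@H](CCC)CC(=O)O)c(O)c3c2O[C@H](C)[C@H](C)C3=O)C1(C)C
F2 | step 13 | C8 epimer of 28 | C=C(C)[C@H]1C[C@@H](C[C@]2(CC=C(C)C)C(=O)C([C@@H](CCC)CC(=O)O)=C(O)C3=C2O[C@H](C)[C@H](C)C3=O)C1(C)C
F3 | step 10 | N,N-dimethylcyclobutaniminium trichlorozincate of 19, both Ca epimers | C[N+](C)=C1CC(Cc2c(O[Si](C)(C)C(C)(C)C)c3[C@@H](CCC)CC(=O)Oc3c4c2O[C@H](C)[C@H](C)C4=O)C1(C)C.Cl[Zn-](Cl)Cl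
F4 | step 10 | Ca epimer of 19 | O=C1C[C@H](Cc2c(O[Si](C)(C)C(C)(C)C)c3[C@@H](CCC)CC(=O)Oc3c4c2O[C@H](C)[C@H](C)C4=O)C1(C)C
F5 | step 5 | C1′ epimer of 10, both C4 epimers | C=CCOc1cc2O[C@H](C)[C@H](C)C(O)c2c3OC(=O)C[C@@H](CCC)c13
F6 | step 5 | C1′ epimer of 11 | C=CCOc1cc2O[C@H](C)[C@H](C)C(=O)c2c3OC(=O)C[C@@H](CCC)c13
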